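A direct plan would start from the purchased bromoguaiacol A1 and add iodine and a second bromine by two electrophilic substitutions to give A2.
It would then demethylate to the iodocatechol A3 and join two such rings to the central CH2–O–CH2 unit by a twofold palladium-catalysed Stille coupling with the distannyl ether A4.
Weakest would be the twofold alkoxymethyl transfer from tin: two slow sp3 transmetalations on the most precious material, a C–I bond to be told apart from two C–Br bonds in each ring, and phthalan closure or catechol–metal binding as ways out.
Weak too would be the ortho-bromination of an iodophenol beside an existing bromine: the site, and the avoidance of ipso attack at C–I, would rest on reagent control alone.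
The third would be the Williamson synthesis of A4 from two stannylmethyl building blocks: stoichiometric tin twice over, only to carry one oxygen and two carbons.
In all, three steps would add single atoms to a ring that was bought.

**Plan of the new route**
The retrosynthesis cuts, in each benzene ring, the bonds C1–C6 and C2–C3 (C1 bears CH2O, C2 and C3 bromine, C4 and C5 oxygen, C6 hydrogen).
C1–C2 of both rings come from the two alkynes of one bis(3-bromopropargyl) ether; C3–C4–C5–C6 come from C2–C3–C4–C5 of a 2-bromo-3,4-disilyloxycyclopentadienone, whose carbonyl carbon leaves as CO.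
The feature that allows this is the mirror plane through the ether oxygen together with the contiguous C(Br)–C(O)–C(O)–C(H) strip of each ring, which is a cyclopentane-1,2,4-trione in disguise.
The ether link and all four C–Br bonds exist before any ring; both arenes arise together, last, in one twofold Diels–Alder/CO-extrusion benzannulation.
No cross-coupling, no tin and no aromatic halogenation occur: bromine is placed on an alkyne terminus and on an enol carbon, where the position is not in question, and the catechols are set free from silyl ethers.

Key step: step 4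

Remark: dipropargyl ether and cyclopentane-1,2,4-trione are taken as purchasable; the trione reacts throughout as its enol, 2-hydroxycyclopent-2-ene-1,4-dione.

**Step 1**
Reactants: 1 dipropargyl ether (3-(prop-2-yn-1-yloxy)prop-1-yne)
Product: 2 bis(3-bromoprop-2-yn-1-yl) ether
Conditions: NBS (2.3 equiv), AgNO3 (10 mol %), acetone, rt, dark
Reagents that add atoms: N-bromosuccinimide, O=C1CCC(=O)N1Br
Why: Silver-catalysed electrophilic bromination of terminal alkynes through the silver acetylide; both termini react alike and the propargylic ether is inert.

**Step 2**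
Reactants: 3 cyclopentane-1,2,4-trione
Product: 4 3-bromo-2-hydroxycyclopent-2-ene-1,4-dione (enol form of 3-bromocyclopentane-1,2,4-trione)
Conditions: NBS (1.0 equiv), MeCN, 0 °C
Reagents that add atoms: N-bromosuccinimide, O=C1CCC(=O)N1Br
Why: Electrophilic α-bromination of an enolised cyclic 1,3-dicarbonyl compound at its enol carbon; C3 and C5 are equivalent by the mirror plane through C4, so a single monobromide should form, and one equivalent of reagent limits dibromination.

**Step 3**
Reactants: 4 3-bromo-2-hydroxycyclopent-2-ene-1,4-dione
Product: 5 2-bromo-3,4-bis[(tert-butyldimethylsilyl)oxy]cyclopenta-2,4-dien-1-one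
Conditions: TBSOTf (2.2 equiv), Et3N (2.6 equiv), CH2Cl2, −78 → 0 °C; pentane, filtration under Ar; used at once
Reagents that add atoms: tert-butyldimethylsilyl trifluoromethanesulfonate, CC(C)(C)[Si](C)(C)OS(=O)(=O)C(F)(F)F
Why: Soft enolisation and O-silylation of ketones with a silyl triflate and an amine; the enol OH and the doubly activated C5 methylene are silylated, and the isomer that keeps the isolated C4 carbonyl with both silyloxy groups in β-positions (a twofold vinylogous ester) should be the thermodynamic one, reached by fast 1,5-silyl shifts between the oxygens.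

**Step 4**
Reactants: 2 bis(3-bromoprop-2-yn-1-yl) ether (1.0 equiv); 5 2-bromo-3,4-bis[(tert-butyldimethylsilyl)oxy]cyclopenta-2,4-dien-1-one (2.5 equiv)
Product: 8 bis{2,3-dibromo-4,5-bis[(tert-butyldimethylsilyl)oxy]benzyl} ether, via mono-cycloadduct ketone 6 (not isolated), via mono-arene bromoalkyne 7 (not isolated)
Conditions: toluene (0.3 M), BHT (1 mol %), 90 → 110 °C, Ar, dark, vented through a bubbler
Reagents that add atoms: none
Why: Each bromoalkyne adds across the α-carbons C2 and C5 of the dienone in a thermal (4+2) cycloaddition and the resulting norbornadien-7-one (6, then its counterpart on the second arm) expels CO in a cheletropic step, so that a benzene ring is left; the closest known reaction type is the Diels–Alder/decarbonylation benzannulation of cyclopentadienones with alkynes, haloalkynes included. Both arenes close in the same intermolecular six-membered mode, two C–C bonds per ring (arene C1–C6 and C2–C3), and aromatise at once, which makes the step irreversible. No stereocentre survives, since the bridgehead centres of 6 disappear with CO. The selectivity needed is the orientation, alkyne C–Br next to dienone C–Br. The two silyloxy groups make the dienone the nucleophilic partner, whose reactive terminus is the unsubstituted C5 (an enol-ether β-carbon not weakened by bromine), while a 1-bromoalkyne accepts nucleophiles at the carbon remote from bromine, here the one that bears CH2O; the larger CH2OR group also avoids the brominated terminus. Dimerisation of 5 should be held back because its only free C=C is an electron-rich silyl enol ether, and the excess of 5 covers what is lost.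

**Step 5**
Reactants: 8 bis{2,3-dibromo-4,5-bis[(tert-butyldimethylsilyl)oxy]benzyl} ether
Product: 9 bis(2,3-dibromo-4,5-dihydroxybenzyl) ether
Conditions: HF·pyridine (excess), pyridine/THF, 0 °C → rt, Ar; aq NaH2PO4 (pH 6) work-up, no alcohol solvents
Reagents that add atoms: none
Why: Fluoride cleavage of aryl silyl ethers under buffered, weakly acidic conditions, so that no phenoxide para to the benzylic ether is formed and the CH2–O–CH2 link is not ionised; no stereocentre is involved.

**Compound list**
1 | dipropargyl ether (3-(prop-2-yn-1-yloxy)prop-1-yne) | C#CCOCC#C | starting material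
2 | bis(3-bromoprop-2-yn-1-yl) ether | BrC#CCOCC#CBr | intermediate
3 | cyclopentane-1,2,4-trione | O=C1CC(=O)C(=O)C1 | starting material
4 | 3-bromo-2-hydroxycyclopent-2-ene-1,4-dione (enol of 3-bromocyclopentane-1,2,4-trione) | OC1=C(Br)C(=O)CC1=O | intermediate
5 | 2-bromo-3,4-bis[(tert-butyldimethylsilyl)oxy]cyclopenta-2,4-dien-1-one | O=C1C(Br)=C(O[Si](C)(C)C(C)(C)C)C(O[Si](C)(C)C(C)(C)C)=C1 | intermediate
6 | 1,2-dibromo-3-{[(3-bromoprop-2-yn-1-yl)oxy]methyl}-5,6-bis[(tert-butyldimethylsilyl)oxy]bicyclo[2.2.1]hepta-2,5-dien-7-one (racemic, not isolated) | O=C1C2(Br)C(Br)=C(COCC#CBr)C1C(O[Si](C)(C)C(C)(C)C)=C2O[Si](C)(C)C(C)(C)C | intermediate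
7 | 3-bromoprop-2-yn-1-yl 2,3-dibromo-4,5-bis[(tert-butyldimethylsilyl)oxy]benzyl ether (not isolated) | BrC#CCOCc1cc(O[Si](C)(C)C(C)(C)C)c(O[Si](C)(C)C(C)(C)C)c(Br)c1Br | intermediate
8 | bis{2,3-dibromo-4,5-bis[(tert-butyldimethylsilyl)oxy]benzyl} ether | CC(C)(C)[Si](C)(C)Oc1cc(COCc2cc(O[Si](C)(C)C(C)(C)C)c(O[Si](C)(C)C(C)(C)C)c(Br)c2Br)c(Br)c(Br)c1O[Si](C)(C)C(C)(C)C | intermediate
9 | bis(2,3-dibromo-4,5-dihydroxybenzyl) ether | Oc1cc(COCc2cc(O)c(O)c(Br)c2Br)c(Br)c(Br)c1O | target

Total step count: 5. Longest linear sequence: 4 steps (3 → 4 → 5 → 8 → 9).

**Steps most likely to fail**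

Step 4. The bromoalkyne may add in the reversed orientation, so that its bromine ends beside hydrogen. The dienone may dimerise faster than the weakly dienophilic haloalkyne captures it. The reaction may also stop after one arm. The fallback sets out from 2 and replaces the five-membered dienone by a six-membered diene that cannot dimerise and reacts only as a nucleophile. Cyclohexane-1,2-dione would be brominated with NBS to 3-bromo-2-hydroxycyclohex-2-en-1-one F1 and silylated with TBSOTf and Et3N to 1-bromo-2,3-bis[(tert-butyldimethylsilyl)oxy]cyclohexa-1,3-diene F2. An Alder–Rickert reaction of 2 with F2 (neat, sealed tube, 160–180 °C) should give the twofold bicyclo[2.2.2]octa-2,5-diene cycloadduct F3, which loses two molecules of ethylene by retro-Diels–Alder reaction and comes back to the route at 8.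

Step 3. Silylation may occur on the wrong carbonyl oxygen, or a silyl group may migrate to give the 2,4-disilyloxy isomer. The dienone may also dimerise on concentration. The fallback sets out from 4 and ties the two neighbouring oxygens into one ring, so that only the 3,4-dioxy dienone can exist. tBu2Si(OTf)2 and 2,6-lutidine should give 2-bromo-3,4-(di-tert-butylsilylenedioxy)cyclopenta-2,4-dien-1-one F4. Cycloaddition with 2 under the conditions of step 4 should give bis[(6,7-dibromo-2,2-di-tert-butyl-1,3,2-benzodioxasilol-5-yl)methyl] ether F5, and HF·pyridine would then lead directly to 9.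

Step 5. The benzylic C–O bond para to a freed phenol may ionise (quinone methide formation) during or after desilylation, and the catechol may oxidise in air. The fallback sets out from 8 and carries the heterolysis through on purpose. HF·pyridine followed by dilute aqueous acid in acetone should give 2,3-dibromo-4,5-dihydroxybenzyl alcohol F6. Acid-catalysed self-etherification of F6 (TsOH cat., MeNO2, molecular sieves, rt, Ar), which runs through the same quinone methide in the absence of other nucleophiles, comes back to the route at 9.

**Further compounds**
F1 | step 4 | 3-bromo-2-hydroxycyclohex-2-en-1-one | O=C1CCCC(Br)=C1O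
F2 | step 4 | 1-bromo-2,3-bis[(tert-butyldimethylsilyl)oxy]cyclohexa-1,3-diene | BrC1=C(O[Si](C)(C)C(C)(C)C)C(O[Si](C)(C)C(C)(C)C)=CCC1
F3 | step 4 | twofold bicyclo[2.2.2]octa-2,5-diene cycloadduct of 2 and F2 (bridgeheads Br and H, racemic/meso mixture) | O(CC1=C(Br)C2(Br)CCC1C(O[Si](C)(C)C(C)(C)C)=C2O[Si](C)(C)C(C)(C)C)CC1=C(Br)C2(Br)CCC1C(O[Si](C)(C)C(C)(C)C)=C2O[Si](C)(C)C(C)(C)C
F4 | step 3 | 2-bromo-3,4-(di-tert-butylsilylenedioxy)cyclopenta-2,4-dien-1-one | O=C1C(Br)=C2O[Si](C(C)(C)C)(C(C)(C)C)OC2=C1
F5 | step 3 | bis[(6,7-dibromo-2,2-di-tert-butyl-1,3,2-benzodioxasilol-5-yl)methyl] ether | CC(C)(C)[Si]1(C(C)(C)C)Oc2cc(COCc3cc4O[Si](C(C)(C)C)(C(C)(C)C)Oc4c(Br)c3Br)c(Br)c(Br)c2O1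
F6 | step 5 | 2,3-dibromo-4,5-dihydroxybenzyl alcohol | OCc1cc(O)c(O)c(Br)c1Br
A1 | direct plan | 5-bromo-2-methoxyphenol | COc1ccc(Br)cc1O
A2 | direct plan | 2,3-dibromo-4-iodo-6-methoxyphenol | COc1cc(I)c(Br)c(Br)c1O
A3 | direct plan | 3,4-dibromo-5-iodobenzene-1,2-diol | Oc1cc(I)c(Br)c(Br)c1O
A4 | direct plan | bis[(tributylstannyl)methyl] ether | CCCC[Sn](CCCC)(CCCC)COC[Sn](CCCC)(CCCC)CCCC
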